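What would be left over of the free base was my first question, for Sunday's and Wednesday's flasks differ from the red run in its charge and in the time.

| flask | electrophile | nucleophile | free base | remark | time |
|---|---|---|---|---|---|
| red | 0.59 M | 1.5 equiv | 1.2 equiv | run made earlier |  |
| Sunday's | 0.59 M | 1.50 equiv | 3.00 equiv |  | 15 h |
| Wednesday's | 0.59 M | 1.50 equiv | 2.00 equiv |  | 15 h |

red run (percent of the electrophile charged)

| time / h | electrophile / % | target / % |
|---|---|---|
| 0.667 | 87.2 | 4.4 |
| 2.00 | 68.4 | 9.9 |
| 4.00 | 53.7 | 14.8 |
| 5.00 | 48.5 | 16.1 |
| 8.00 | 45.3 | 18.2 |

(each reading ± 1 percentage point)

- what has gone from electrophile into another species counts as reacted, even if it can come back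
- no earlier run changes the charge of free base; that part of a forecast is a guess

1. part of the electrophile that has reacted at the end, Sunday's
2. part of the electrophile that has reacted at the end, Wednesday's
3. what raising the equivalents of free base from its lowest to its highest value here does to the part of the electrophile that has reacted (changes below 5 percentage points count as none) (no change / it falls / it rises)

I counted turnovers of the free base, guessing that each target takes one. The red run's last reading, 18.2% of target on 1.2 equiv of free base, gave 15.2% in what I call the base load, target made per free base charged. That is far less than the whole charge, so free base did not look like the limiting reagent even at its lowest charge, and I expected no change from adding more, though no earlier run tested this. Carrying the fall of electrophile between the last two readings straight on to 15 h gave me 62.2% reacted in both flasks.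

The forecast differed from me: 88% for Sunday's, 78% for Wednesday's, and it rises, on the ground that “The abrupt stall suggests either a reversible adduct with the base or exhaustion of the base”.

The simulation gave 62.8% for Sunday's and 62.6% for Wednesday's, so no change, a difference of 0.18 percentage points.

    electrophile + nucleophile → acid set free + target (k = 0.00130 L mol⁻¹ min⁻¹)
    nucleophile + acid set free ⇌ protonated nucleophile, settled at all times (K = 18.0 L mol⁻¹)
    acid set free + free base ⇌ salt of the base (K = 1600 L mol⁻¹, k = 0.0160 L mol⁻¹ min⁻¹)
    electrophile + target → side product (k = 0.00110 L mol⁻¹ min⁻¹)
    electrophile ⇌ dormant form (K = 0.740, k = 0.00270 min⁻¹)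
    2 nucleophile → homo dimer (k = 0.00110 L mol⁻¹ min⁻¹)

A turnover is one acid set free. The side product holds one turnover but counts double in its percentage, so I added it to the target at a weight of 0.5. Sunday's flask at 15.0 h then carried a base load of 9.49%, with 92% of its free base left. The same flask left until 2.5 d reckons to 14.3%; it held 86% of its free base, with 77.8% of its electrophile reacted.

The data are simulated with made-up constants, and the scatter is random.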